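## Retrosynthetic overview

1. Target 11 ⇐ diol 10 by OH-directed hydrogenation of the ring C=C, which sets C8.
2. 10 ⇐ bis-sultam 9 by reductive cleavage of both N-acyl sultams; the auxiliary is recovered.
3. 9 ⇐ two molecules of N-sinapoyl sultam 6 in one flask: phenoxyl-radical C8–C8′ coupling (sets C8′), tautomerisation of one quinone methide, then intramolecular quinone-methide Friedel–Crafts closure C6–C7′ (sets C7′, trans).
4. 6 ⇐ sinapic acid 1 + camphorsultam 2.
5. Ring order: only the cyclohexene ring of the tetralin is built (step 2); both arenes come from sinapic acid.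

Assumption: the N-enoyl sultam is taken to follow the usual Oppolzer sense (bonding at the Cα-re face for the (2R)-sultam), so the (2S)-sultam is used to get the Cα-si bonding that C8′ needs; this sense is unverified, and both antipodes are sold. C7/C8/C9 and C7′/C8′/C9′ are lignan numbering.

## Route

Step 1
Reactants: 1 sinapic acid; 2 (1R)-(+)-2,10-camphorsultam [(2S)-bornane-10,2-sultam]
Product: 6 N-[(E)-sinapoyl]-(2S)-bornane-10,2-sultam, via bis-TMS sinapate 3 (not isolated), via O-TMS sinapoyl chloride 4 (not isolated), via O-TMS N-sinapoyl sultam 5 (not isolated)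
Conditions: HMDS, cat. TMSCl, CH2Cl2, 40 °C, evaporate; (COCl)2, cat. DMF, CH2Cl2, 0 °C; 2, Et3N, DMAP (10 mol%), 0 °C → rt; 1 M HCl/MeOH work-up
Reagents that add atoms: none
Why: Transient O-silylation masks the phenol and gives the silyl ester, which oxalyl chloride/DMF converts to the acid chloride under neutral conditions; DMAP-catalysed N-acylation of the sultam and acidic cleavage of the aryl silyl ether give the (E)-enoyl sultam, with no stereocentre formed.

Step 2
Reactants: 6 N-[(E)-sinapoyl]-(2S)-bornane-10,2-sultam (2 equiv)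
Product: 9 (1S,2R)-7-hydroxy-1-(4-hydroxy-3,5-dimethoxyphenyl)-6,8-dimethoxy-1,2-dihydronaphthalene-2,3-dicarbonyl bis[(2S)-bornane-10,2-sultam], via bis-quinone methide 7 (not isolated), via mono-quinone methide 8 (not isolated)
Conditions: FeCl3·6H2O (1.1 equiv per 6), acetone–H2O 9:1, −20 °C → rt; recrystallisation (EtOAc/hexane) to a single diastereomer
Reagents that add atoms: none
Why: Proposed new method: Fe(III) oxidises each phenol to a phenoxyl radical and two radicals couple C8–C8′, each on the Cα-si face left open by its (2S)-sultam, giving (R,R)-bis-quinone methide 7; loss of the acidic C8–H re-forms one phenol-cinnamoyl unit (8), whose C6 (ortho/para to OMe) adds to the remaining quinone methide at C7′ in a six-membered Friedel–Crafts closure anti to the C8′ acyl group, giving the 1,2-trans product; the closest known reactions are the FeCl3 oxidative dimerisation of sinapate esters to thomasidioates and sultam-controlled radical C–C bond formation at Cα.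

Step 3
Reactants: 9 bis-sultam dihydronaphthalene
Product: 10 [(1S,2R)-7-hydroxy-1-(4-hydroxy-3,5-dimethoxyphenyl)-6,8-dimethoxy-1,2-dihydronaphthalene-2,3-diyl]dimethanol
Conditions: LiAlH4 (4 equiv), THF, −40 → 0 °C; Rochelle-salt work-up; 2 recovered
Reagents that add atoms: none
Why: Hydride cleavage of N-acyl sultams to primary alcohols is the standard auxiliary removal; 1,2-attack should be favoured on the enoyl unit because its β-carbon is deactivated by the para-phenoxide formed first, and the low temperature protects the acidic C2–H, so C1 and C2 are untouched.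

Step 4
Reactants: 10 dihydronaphthalene diol
Product: 11 (+)-lyoniresinol, (6R,7R,8S)-8-(4-hydroxy-3,5-dimethoxyphenyl)-6,7-bis(hydroxymethyl)-1,3-dimethoxy-5,6,7,8-tetrahydronaphthalen-2-ol
Conditions: H2 (1 atm), [Ir(cod)(PCy3)(py)]BArF (5 mol%), CH2Cl2, rt
Reagents that add atoms: none
Why: Hydroxyl-directed hydrogenation (Crabtree type): iridium bound to the homoallylic C8′–CH2OH delivers H2 to the alkene face syn to that group, which is also the face anti to the pseudo-axial C7′ aryl, so H at C8 ends cis to C8′–CH2OH and the new CH2OH trans to it (8R, all-trans).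

## Compound list

1 | sinapic acid, (E)-3-(4-hydroxy-3,5-dimethoxyphenyl)prop-2-enoic acid | COc1cc(/C=C/C(=O)O)cc(OC)c1O | starting material
2 | (1R)-(+)-2,10-camphorsultam, (2S)-bornane-10,2-sultam, (3aR,6S,7aS) | CC1(C)[C@H]2CC[C@@]13CS(=O)(=O)N[C@H]3C2 | starting material
3 | trimethylsilyl (E)-3-[3,5-dimethoxy-4-(trimethylsilyloxy)phenyl]prop-2-enoate | COc1cc(/C=C/C(=O)O[Si](C)(C)C)cc(OC)c1O[Si](C)(C)C | intermediate
4 | (E)-3-[3,5-dimethoxy-4-(trimethylsilyloxy)phenyl]prop-2-enoyl chloride | COc1cc(/C=C/C(Cl)=O)cc(OC)c1O[Si](C)(C)C | intermediate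
5 | N-[(E)-3-(3,5-dimethoxy-4-trimethylsilyloxyphenyl)prop-2-enoyl]-(2S)-bornane-10,2-sultam | COc1cc(/C=C/C(=O)N2[C@H]3C[C@@H]4CC[C@@]3(CS2(=O)=O)C4(C)C)cc(OC)c1O[Si](C)(C)C | intermediate
6 | N-[(E)-sinapoyl]-(2S)-bornane-10,2-sultam | COc1cc(/C=C/C(=O)N2[C@H]3C[C@@H]4CC[C@@]3(CS2(=O)=O)C4(C)C)cc(OC)c1O | intermediate
7 | (2R,3R)-2,3-bis[(3,5-dimethoxy-4-oxocyclohexa-2,5-dien-1-ylidene)methyl]butanedioyl bis[(2S)-bornane-10,2-sultam] | COC1=CC(=C[C@@H](C(=O)N2[C@H]3C[C@@H]4CC[C@@]3(CS2(=O)=O)C4(C)C)[C@@H](C=C2C=C(OC)C(=O)C(OC)=C2)C(=O)N2[C@H]3C[C@@H]4CC[C@@]3(CS2(=O)=O)C4(C)C)C=C(OC)C1=O | intermediate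
8 | (R,E)-2-[(3,5-dimethoxy-4-oxocyclohexa-2,5-dien-1-ylidene)methyl]-3-(4-hydroxy-3,5-dimethoxybenzylidene)butanedioyl bis[(2S)-bornane-10,2-sultam] | COc1cc(/C=C(/C(=O)N2[C@H]3C[C@@H]4CC[C@@]3(CS2(=O)=O)C4(C)C)[C@@H](C=C2C=C(OC)C(=O)C(OC)=C2)C(=O)N2[C@H]3C[C@@H]4CC[C@@]3(CS2(=O)=O)C4(C)C)cc(OC)c1O | intermediate
9 | (1S,2R)-7-hydroxy-1-(4-hydroxy-3,5-dimethoxyphenyl)-6,8-dimethoxy-1,2-dihydronaphthalene-2,3-dicarbonyl bis[(2S)-bornane-10,2-sultam] (1,2-trans) | COc1cc([C@H]2c3c(cc(OC)c(O)c3OC)C=C(C(=O)N4[C@H]5C[C@@H]6CC[C@@]5(CS4(=O)=O)C6(C)C)[C@@H]2C(=O)N2[C@H]4C[C@@H]5CC[C@@]4(CS2(=O)=O)C5(C)C)cc(OC)c1O | intermediate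
10 | [(1S,2R)-7-hydroxy-1-(4-hydroxy-3,5-dimethoxyphenyl)-6,8-dimethoxy-1,2-dihydronaphthalene-2,3-diyl]dimethanol | COc1cc([C@H]2c3c(cc(OC)c(O)c3OC)C=C(CO)[C@@H]2CO)cc(OC)c1O | intermediate
11 | (+)-lyoniresinol, (6R,7R,8S)-8-(4-hydroxy-3,5-dimethoxyphenyl)-6,7-bis(hydroxymethyl)-1,3-dimethoxy-5,6,7,8-tetrahydronaphthalen-2-ol (aryl/CH2OH/CH2OH all-trans) | COc1cc([C@H]2c3c(cc(OC)c(O)c3OC)C[C@@H](CO)[C@@H]2CO)cc(OC)c1O | target

## Step count and risks

Total steps: 4. Longest linear sequence: 4 (1 → 6 → 9 → 10 → 11).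

Steps most likely to fail:

**Step 2** (facial selectivity of the radical coupling, competing 8–O–4 coupling, over-oxidation to the naphthalene). The fallback sets out from 1 and comes back at 10. Compound 1 is esterified (MeOH, cat. H2SO4, reflux) to methyl (E)-sinapate F1. The same FeCl3 cascade, now without auxiliary, gives racemic trans-dimethyl thomasidioate, and preparative chiral SFC isolates dimethyl (1S,2R)-7-hydroxy-1-(4-hydroxy-3,5-dimethoxyphenyl)-6,8-dimethoxy-1,2-dihydronaphthalene-2,3-dicarboxylate F2. DIBAL-H (CH2Cl2/THF, −78 → 0 °C) reduces both esters to give 10. Absolute configuration then comes from resolution instead of the auxiliary.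

**Step 3** (conjugate reduction of the enoyl sultam, or deprotonation at the doubly activated C2–H with epimerisation or alkene migration). The fallback sets out from 9 and comes back at 10. Ti(OEt)4 in refluxing EtOH exchanges both N-acyl sultams for ethyl esters without base, giving diethyl (1S,2R)-7-hydroxy-1-(4-hydroxy-3,5-dimethoxyphenyl)-6,8-dimethoxy-1,2-dihydronaphthalene-2,3-dicarboxylate F3 and free 2. DIBAL-H (CH2Cl2, −78 → 0 °C) then gives 10 by clean 1,2-reduction.

**Step 4** (catalyst inhibition by the tetraol, poor solubility in CH2Cl2, or wrong face). The fallback sets out from 9 and comes back at 11, so C8 is set at the ester level. Compound 9 is ethanolysed as above to diethyl (1S,2R)-7-hydroxy-1-(4-hydroxy-3,5-dimethoxyphenyl)-6,8-dimethoxy-1,2-dihydronaphthalene-2,3-dicarboxylate F3. Hydrogenation over Pd/C (EtOAc, 1 atm H2) from the face anti to the pseudo-axial C1 aryl gives diethyl (1S,2R,3R)-7-hydroxy-1-(4-hydroxy-3,5-dimethoxyphenyl)-6,8-dimethoxy-1,2,3,4-tetrahydronaphthalene-2,3-dicarboxylate F4. Any 2,3-cis isomer is equilibrated at C3 with NaOEt/EtOH, which is safe once no alkene is left to migrate. LiAlH4 (THF, 0 °C) reduces F4 to 11.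

## Further compounds

F1 | step 2 | methyl (E)-3-(4-hydroxy-3,5-dimethoxyphenyl)prop-2-enoate (methyl sinapate) | COc1cc(/C=C/C(=O)OC)cc(OC)c1O
F2 | step 2 | dimethyl (1S,2R)-7-hydroxy-1-(4-hydroxy-3,5-dimethoxyphenyl)-6,8-dimethoxy-1,2-dihydronaphthalene-2,3-dicarboxylate | COc1cc([C@H]2c3c(cc(OC)c(O)c3OC)C=C(C(=O)OC)[C@@H]2C(=O)OC)cc(OC)c1O
F3 | step 3 | diethyl (1S,2R)-7-hydroxy-1-(4-hydroxy-3,5-dimethoxyphenyl)-6,8-dimethoxy-1,2-dihydronaphthalene-2,3-dicarboxylate | COc1cc([C@H]2c3c(cc(OC)c(O)c3OC)C=C(C(=O)OCC)[C@@H]2C(=O)OCC)cc(OC)c1O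
F4 | step 4 | diethyl (1S,2R,3R)-7-hydroxy-1-(4-hydroxy-3,5-dimethoxyphenyl)-6,8-dimethoxy-1,2,3,4-tetrahydronaphthalene-2,3-dicarboxylate | COc1cc([C@H]2c3c(cc(OC)c(O)c3OC)C[C@@H](C(=O)OCC)[C@@H]2C(=O)OCC)cc(OC)c1O
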